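**Assumption:** the SMILES has no stereocentre and a 20-membered ring cannot hold a stereogenic axis, so the target is achiral; "single enantiomer" is read as the single constitutional isomer drawn.

## Structural features

The target is a 20-membered macrocyclic bis(bibenzyl). Four benzene rings are joined in the cyclic order A–O–B–CH2CH2–C–O–D–CH2CH2–A by two diaryl ether oxygens and two ethano bridges. Ring A is 1,2,4-trisubstituted (bridge carbon at C1, free OH at C3, ether oxygen to ring B at C4), ring B is a meta-phenylene, ring C a para-phenylene, and ring D is 1,2,4-trisubstituted with the opposite pattern (bridge carbon at C1, ether oxygen to ring C at C3, free OH at C4). There is no stereocentre and no stereogenic axis, so no stereocontrol is needed. The fragile parts are the electron-rich catechol mono-aryl ether rings A and D: they are oxidation-prone as free phenols, and their benzylic carbons ionise easily once they carry a leaving group. The real difficulty is twofold: the two ortho-oxygenated diaryl ethers have opposite regiochemistry relative to their bridge carbons, and the strain-free but entropically costly 20-membered ring must be closed. The key step exploits the A–CH2–CH2–D bridge, whose two carbons are both benzylic. They can first be tied together through sulfur (benzylic halides are ideal partners for sulfide, and both α-sulfonyl CH2 groups are benzylically acidified), and the CH2–CH2 bond is then made inside the ring with loss of SO2. Because the bridge is saturated in the target, the alkene geometry produced by that contraction is of no consequence.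

## Logic of the disconnections

**21 ⇒ 20 ⇒ 19.** The two O–CH3 bonds are cut last and the A–D bridge is traced back to a CH=CH unit. The phenols stay masked through all basic, oxidative and halogenating steps, and the alkene is what the key step delivers. The demands are that BBr3 cleaves only alkyl–O bonds (diaryl ethers are inert) and that hydrogenation has nothing else to reduce in 19.

**19 ⇒ 16 (key).** The C–C bond between the benzylic carbons of rings A and D is cut and the two carbons are rejoined through an SO2 group, turning the 20-membered carbocycle into a 21-membered sulfone. Ring closure and C–C bond formation are thereby separated: the ring is closed through sulfur and the carbon bond is then made intramolecularly from two carbons held 1,3 to each other. The gain is a seco-precursor with two identical termini instead of differentiated ones. The forward step needs clean mono-halogenation α to sulfur and SO2 extrusion in the presence of only ether functions. The A–D bridge is chosen over the B–C bridge because its two carbons are then the carbonyl carbons that activate both SNAr ether formations.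

**16 ⇒ 14 ⇒ 12.** The two C–S bonds are cut, leading to sulfide ion and a bis(benzylic bromide). Sulfide and the intermediate thiolate are among the fastest nucleophiles towards benzylic bromides, which suits ring closure at high dilution. The demand is that the electron-rich bromides of 12 meet sulfur before they ionise or solvolyse, and that oxidation to 16 stops cleanly at sulfur.

**12 ⇒ 11 ⇒ 10.** No skeletal bond is cut; both C–Br bonds go back to C–OH and then to an aldehyde (ring A) and a methyl ester (ring D). One hydride reduction levels both carbonyls, so no terminus needs protection. The demand is only that the bromide formation is run cold and 12 is used at once.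

**10 ⇒ 8 + 9.** The bond between the ether oxygen and C4 of ring A is cut. The para-formyl group of 9 activates fluoride displacement and then becomes the bridge carbon, and the ortho-methoxy group is the masked ring-A hydroxyl. The demand is a phenoxide SNAr on a fluoride that carries an ortho donor, without saponifying the ester.

**8 ⇒ 7 ⇒ 2 + 5.** The B–C ethano bridge is cut as a C=C bond between the benzylic carbon of ring B and the formyl carbon of ring C. This splits the chain into a one-ring ylide precursor and a two-ring aldehyde. The demand is that the ylide from 2 reacts with its phenol unprotected, which the meta relationship (no conjugation between phenoxide and ylide carbon) allows.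

**5 ⇒ 3 + 4; 2 ⇒ 1.** The bond between the ether oxygen and C4 of ring C is cut; the para-formyl group of 4 activates the SNAr and then serves as the Wittig carbonyl. The C–P bond of 2 is cut back to the benzylic alcohol 1. Both are single operations on commercial materials; the ester of 3 must survive carbonate in DMF.

## Other disconnections considered

**Alternative 1:** (first to mind) Cut the A–D bridge as a C=C bond formed directly in the ring-closing event. The forward step is a macrocyclising Wittig reaction of the seco phosphonium aldehyde A1 at high dilution, giving 19. The chosen plan is preferred because A1 needs the two benzylic termini at different oxidation levels. From 10 that means acetal protection, ester reduction, bromination, phosphonium formation and deprotection, where the chosen route needs one reduction and one bromination. In A1 the ring closure and the C–C bond formation are also the same bimolecular-type event between a moderately nucleophilic semi-stabilised ylide and an aldehyde, so oligomerisation competes on equal terms. The sulfur route closes the ring with a far faster thiolate/benzyl bromide pair and forms the C–C bond unimolecularly.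

**Alternative 2:** Cut the aryl C–O bond between rings A and B and close the ring by intramolecular SNAr. The forward step is cyclisation of the fluoro-nitro phenol A2 with base at high dilution to the nitro macrocycle A3, followed by conversion of NO2 into OH. SNAr macro-etherification is mechanistically sound, but it needs an ortho-nitro activator that is not in the target, which costs three post-cyclisation operations (reduction, diazotisation, hydrolysis) on an electron-rich macrocycle. The linear precursor also needs two separate stilbene syntheses, one of them in the presence of a nitro group that rules out simple catalytic hydrogenation. In the chosen plan both ether bonds are made intermolecularly with activators that end up as skeleton carbons.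

**Alternative 3:** Cut both ethano bridges at once, assembling the macrocycle from two diaryl ether halves. The forward step is a [1+1] double thioether formation of the bis(benzylic bromide) A4 with the dithiol A5 to give the 22-membered dithia-macrocycle A6, followed by double oxidation, twofold Ramberg–Bäcklund contraction and hydrogenation to 20. This is more convergent and avoids the Wittig sequence, but the termini are not differentiated. Each bromide of A4 can pair with either thiol of A5, so the constitutional isomer A7 (ring A bridged to ring C, ring B to ring D) is expected beside A6, with the same mass and nearly the same polarity. Fixing the orientation would need stepwise differentiation of four termini and more steps than the chosen route, in which the B–C bridge is made first and only one orientation of ring closure is possible.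

Key step: step 10

## Route

Step 1
Reactants: 1 3-(hydroxymethyl)phenol
Product: 2 (3-hydroxybenzyl)triphenylphosphonium bromide
Conditions: PPh3·HBr (1.05 equiv), MeCN, reflux
Reagents that add atoms: triphenylphosphine hydrobromide, [Br-].[PH+](c1ccccc1)(c1ccccc1)c1ccccc1
Why: Direct phosphonium salt formation from a benzylic alcohol: HBr converts the alcohol into the benzylic bromide in situ and PPh3 displaces it (SN2); the phenol is inert under these acidic conditions.

Step 2
Reactants: 3 methyl 3-hydroxy-4-methoxybenzoate; 4 4-fluorobenzaldehyde
Product: 5 methyl 3-(4-formylphenoxy)-4-methoxybenzoate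
Conditions: K2CO3, DMF, 110 °C
Reagents that add atoms: none
Why: Nucleophilic aromatic substitution (SNAr): the phenoxide of 3 displaces fluoride para to the formyl group through a Meisenheimer intermediate; the methyl ester is stable to dry carbonate.

Step 3
Reactants: 2 (3-hydroxybenzyl)triphenylphosphonium bromide; 5 methyl 3-(4-formylphenoxy)-4-methoxybenzoate
Product: 7 methyl 3-{4-[2-(3-hydroxyphenyl)ethenyl]phenoxy}-4-methoxybenzoate (E/Z mixture), via phenoxide ylide 6 (not isolated)
Conditions: NaOMe (2.2 equiv), MeOH, 0 °C → rt; 1 M HCl work-up
Reagents that add atoms: none
Why: Wittig olefination of a semi-stabilised benzylic ylide with an aryl aldehyde; the meta-phenoxide is not conjugated with the ylide carbon, so nucleophilicity is kept, and methoxide/methanol leaves the methyl ester unchanged. The E/Z mixture is irrelevant because step 4 saturates the alkene.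

Step 4
Reactants: 7 methyl 3-{4-[2-(3-hydroxyphenyl)ethenyl]phenoxy}-4-methoxybenzoate (E/Z mixture)
Product: 8 methyl 3-{4-[2-(3-hydroxyphenyl)ethyl]phenoxy}-4-methoxybenzoate
Conditions: H2 (1 atm), 10% Pd/C, EtOAc–MeOH, rt
Reagents that add atoms: none
Why: Heterogeneous catalytic hydrogenation of a stilbene; ester, phenol and diaryl ether are not reduced under these conditions.

Step 5
Reactants: 8 methyl 3-{4-[2-(3-hydroxyphenyl)ethyl]phenoxy}-4-methoxybenzoate; 9 4-fluoro-3-methoxybenzaldehyde
Product: 10 methyl 3-[4-(2-{3-(4-formyl-2-methoxyphenoxy)phenyl}ethyl)phenoxy]-4-methoxybenzoate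
Conditions: K2CO3, DMF, 130 °C
Reagents that add atoms: none
Why: Second SNAr: the ring-B phenoxide displaces the fluoride para to the formyl group of 9, setting the ring A ether with OMe ortho to it; the higher temperature compensates for the ortho-methoxy donor.

Step 6
Reactants: 10 methyl 3-[4-(2-{3-(4-formyl-2-methoxyphenoxy)phenyl}ethyl)phenoxy]-4-methoxybenzoate
Product: 11 {3-[4-(2-{3-[4-(hydroxymethyl)-2-methoxyphenoxy]phenyl}ethyl)phenoxy]-4-methoxyphenyl}methanol
Conditions: LiAlH4, THF, 0 °C → rt; Fieser work-up
Reagents that add atoms: none
Why: Hydride reduction of aldehyde and ester in one operation brings both benzylic termini to the same oxidation level; aryl ethers are inert.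

Step 7
Reactants: 11 {3-[4-(2-{3-[4-(hydroxymethyl)-2-methoxyphenoxy]phenyl}ethyl)phenoxy]-4-methoxyphenyl}methanol
Product: 12 4-(bromomethyl)-2-[4-(2-{3-[4-(bromomethyl)-2-methoxyphenoxy]phenyl}ethyl)phenoxy]-1-methoxybenzene
Conditions: PBr3, CH2Cl2, 0 °C; used crude in step 8
Reagents that add atoms: phosphorus tribromide, BrP(Br)Br
Why: Conversion of benzylic alcohols into bromides through the phosphite esters; the electron-rich benzylic positions react fast at 0 °C, and immediate use limits ionisation of the product.

Step 8
Reactants: 12 4-(bromomethyl)-2-[4-(2-{3-[4-(bromomethyl)-2-methoxyphenoxy]phenyl}ethyl)phenoxy]-1-methoxybenzene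
Product: 14 21-membered macrocyclic sulfide (ring A–CH2–S–CH2–ring D), via bromo thiolate 13 (not isolated)
Conditions: Na2S·9H2O (1.05 equiv, in DMF–H2O 9:1) and 12 (in THF) added simultaneously by syringe pump over 12 h to DMF, rt, N2, final concentration about 2 mM
Reagents that add atoms: sodium sulfide nonahydrate, O.O.O.O.O.O.O.O.O.[Na+].[Na+].[S-2]
Why: Double SN2 thioether formation as used for thia-cyclophanes: the first displacement gives thiolate 13, whose intramolecular attack on the remaining benzylic bromide closes a strain-free 21-membered ring. The high rate of thiolate/benzyl bromide substitution lets ring closure compete with oligomerisation under simultaneous slow addition.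

Step 9
Reactants: 14 21-membered macrocyclic sulfide (ring A–CH2–S–CH2–ring D)
Product: 16 21-membered macrocyclic sulfone (ring A–CH2–SO2–CH2–ring D), via macrocyclic sulfoxide 15 (not isolated)
Conditions: mCPBA (2.3 equiv), CH2Cl2, 0 °C → rt
Reagents that add atoms: 3-chloroperoxybenzoic acid, OOC(=O)c1cccc(Cl)c1
Why: Stepwise electrophilic oxygen transfer to sulfur (sulfide → sulfoxide → sulfone); sulfur is far more nucleophilic than the anisole-type rings, so no ring oxidation is expected at this temperature.

Step 10
Reactants: 16 21-membered macrocyclic sulfone (ring A–CH2–SO2–CH2–ring D)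
Product: 19 20-membered macrocyclic stilbene (ring A–CH=CH–ring D; E/Z mixture), via α-bromo sulfone 17 (not isolated), via episulfone 18 (not isolated)
Conditions: KOH/Al2O3, BrCCl2CCl2Br (1.2 equiv), t-BuOH–THF, rt
Reagents that add atoms: none
Why: KOH on alumina deprotonates one of the two benzylic α-sulfonyl CH2 groups of 16, and the carbanion abstracts Br+ from BrCCl2CCl2Br (which collapses to Cl2C=CCl2 and bromide) to give α-bromo sulfone 17; it is immaterial which CH2 is brominated. Deprotonation at the other benzylic α′ carbon then triggers 1,3-displacement of bromide (3-exo-tet) to episulfone 18, which loses SO2 cheletropically to give 19. This is the Ramberg–Bäcklund reaction in its in situ halogenation (Meyers–Chan type) form; the closest precedents are the conversion of dibenzyl sulfones into stilbenes and the ring contraction of thia-cyclophane sulfones. The ring closed is the 20-membered carbocycle, formed by contraction of the 21-membered sulfone: the C–C bond arises within a three-membered ring from two carbons already held 1,3 to each other, so this bond formation is unimolecular and needs no dilution. No stereocentre of the target is created; the stereocentres of 17 and 18 and the E/Z geometry of 19 disappear in the extrusion and in step 11. The selectivity needed is mono- over poly-halogenation, secured by fast cyclisation of the doubly benzylic-activated α-bromo sulfone anion and a near-stoichiometric bromine donor; the B–C bridge CH2 groups are far less acidic, and the methyl and diaryl ethers are inert to KOH.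

Step 11
Reactants: 19 20-membered macrocyclic stilbene (ring A–CH=CH–ring D; E/Z mixture)
Product: 20 macrocyclic bis(bibenzyl) dimethyl ether (the target with both OH groups as OMe)
Conditions: H2 (1 atm), 10% Pd/C, EtOAc–THF, rt
Reagents that add atoms: none
Why: Catalytic hydrogenation of the only C=C bond; both alkene isomers converge on the same saturated bridge.

Step 12
Reactants: 20 macrocyclic bis(bibenzyl) dimethyl ether (the target with both OH groups as OMe)
Product: 21 target macrocycle (CNP0329842.0)
Conditions: BBr3 (6 equiv), CH2Cl2, −78 °C → rt; then H2O
Reagents that add atoms: none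
Why: Lewis acid demethylation of aryl methyl ethers (bromide attacks the O-methyl carbon of the boron-complexed ether); diaryl ether C–O bonds are not cleaved because neither carbon is open to SN2 attack.

## Compound list

1 | 3-(hydroxymethyl)phenol (3-hydroxybenzyl alcohol) | OCc1cccc(O)c1 | starting material
2 | (3-hydroxybenzyl)triphenylphosphonium bromide | [Br-].Oc1cccc(C[P+](c2ccccc2)(c2ccccc2)c2ccccc2)c1 | intermediate
3 | methyl 3-hydroxy-4-methoxybenzoate (methyl isovanillate) | COC(=O)c1ccc(OC)c(O)c1 | starting material
4 | 4-fluorobenzaldehyde | O=Cc1ccc(F)cc1 | starting material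
5 | methyl 3-(4-formylphenoxy)-4-methoxybenzoate | COC(=O)c1ccc(OC)c(Oc2ccc(C=O)cc2)c1 | intermediate
6 | sodium 3-[(triphenyl-λ5-phosphanylidene)methyl]phenolate (phenoxide ylide) | [Na+].[O-]c1cccc(C=P(c2ccccc2)(c2ccccc2)c2ccccc2)c1 | intermediate (not isolated)
7 | methyl 3-{4-[2-(3-hydroxyphenyl)ethenyl]phenoxy}-4-methoxybenzoate (E/Z mixture) | COC(=O)c1ccc(OC)c(Oc2ccc(C=Cc3cccc(O)c3)cc2)c1 | intermediate
8 | methyl 3-{4-[2-(3-hydroxyphenyl)ethyl]phenoxy}-4-methoxybenzoate | COC(=O)c1ccc(OC)c(Oc2ccc(CCc3cccc(O)c3)cc2)c1 | intermediate
9 | 4-fluoro-3-methoxybenzaldehyde | COc1cc(C=O)ccc1F | starting material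
10 | methyl 3-[4-(2-{3-(4-formyl-2-methoxyphenoxy)phenyl}ethyl)phenoxy]-4-methoxybenzoate | COC(=O)c1ccc(OC)c(Oc2ccc(CCc3cccc(Oc4ccc(C=O)cc4OC)c3)cc2)c1 | intermediate
11 | {3-[4-(2-{3-[4-(hydroxymethyl)-2-methoxyphenoxy]phenyl}ethyl)phenoxy]-4-methoxyphenyl}methanol | COc1ccc(CO)cc1Oc1ccc(CCc2cccc(Oc3ccc(CO)cc3OC)c2)cc1 | intermediate
12 | 4-(bromomethyl)-2-[4-(2-{3-[4-(bromomethyl)-2-methoxyphenoxy]phenyl}ethyl)phenoxy]-1-methoxybenzene | COc1ccc(CBr)cc1Oc1ccc(CCc2cccc(Oc3ccc(CBr)cc3OC)c2)cc1 | intermediate
13 | sodium thiolate of 12 in which one CH2Br has become CH2S− (drawn with sulfur on the ring D side; the ring A isomer leads to the same 14) | [Na+].COc1ccc(C[S-])cc1Oc1ccc(CCc2cccc(Oc3ccc(CBr)cc3OC)c2)cc1 | intermediate (not isolated)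
14 | 21-membered macrocyclic sulfide: 20 with the ring A–CH2CH2–ring D bridge replaced by CH2–S–CH2 | COc1cc2ccc1Oc1cccc(c1)CCc1ccc(cc1)Oc1cc(ccc1OC)CSC2 | intermediate
15 | 21-membered macrocyclic sulfoxide (racemic at sulfur) | COc1cc2ccc1Oc1cccc(c1)CCc1ccc(cc1)Oc1cc(ccc1OC)CS(=O)C2 | intermediate (not isolated)
16 | 21-membered macrocyclic sulfone: ring A–CH2–SO2–CH2–ring D | COc1cc2ccc1Oc1cccc(c1)CCc1ccc(cc1)Oc1cc(ccc1OC)CS(=O)(=O)C2 | intermediate
17 | α-bromo sulfone of 16 (racemic; drawn with Br on the ring A benzylic carbon, the ring D regioisomer reacts the same way) | COc1cc2ccc1Oc1cccc(c1)CCc1ccc(cc1)Oc1cc(ccc1OC)CS(=O)(=O)C2Br | intermediate (not isolated)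
18 | episulfone (2,3-diaryl thiirane 1,1-dioxide fused into the macrocycle; cis/trans mixture) | COc1cc2ccc1Oc1cccc(c1)CCc1ccc(cc1)Oc1cc(ccc1OC)C1C2S1(=O)=O | intermediate (not isolated)
19 | 20-membered macrocyclic stilbene: 20 with CH=CH between rings A and D (E/Z mixture) | COc1cc2ccc1Oc1cccc(c1)CCc1ccc(cc1)Oc1cc(ccc1OC)C=C2 | intermediate
20 | macrocyclic bis(bibenzyl) dimethyl ether (target with both OH as OMe) | COc1cc2ccc1Oc1cccc(c1)CCc1ccc(cc1)Oc1cc(ccc1OC)CC2 | intermediate
21 | target macrocyclic bis(bibenzyl), CNP0329842.0 (achiral) | Oc1cc2ccc1Oc1cccc(c1)CCc1ccc(cc1)Oc1cc(ccc1O)CC2 | target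

## Step count and risk

Total step count: 12. Longest linear sequence: 11 (steps 1, 3–12); step 2 is a one-step convergent branch.

**Step 10 (key step).** The most likely failure is a second bromination of the α-bromo sulfone anion before it cyclises, or incomplete 1,3-elimination in the flexible ring, either of which lowers the mass balance of the contraction. Fallback: set out from sulfide 14 and irradiate (254 nm, quartz, degassed trimethyl phosphite, dilute). C–S homolysis and capture of the sulfur by phosphite leave a tethered bis-benzylic diradical that recombines to the ethano bridge. This gives 20 directly and rejoins the route there, bypassing steps 9–11; it makes no new compound (F0).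

**Step 8.** Intermolecular S-alkylation (oligomerisation) can outrun ring closure, and the electron-rich benzylic bromides can ionise or solvolyse before sulfur reaches them. Fallback: abandon the sulfur bridge for a carbonyl coupling. Set out from diol 11 and oxidise with MnO2 (CH2Cl2, rt) to the dialdehyde 3-[4-(2-{3-(4-formyl-2-methoxyphenoxy)phenyl}ethyl)phenoxy]-4-methoxybenzaldehyde F1. Close the ring by intramolecular McMurry coupling (TiCl4, Zn, pyridine, THF, reflux, slow addition) to reach stilbene 19, where the route is rejoined.

**Step 3.** The doubly deprotonated reagent (phenoxide ylide) may be poorly soluble and slow to add to the aldehyde, so that base-induced side reactions of the aldehyde take over. Fallback: build the B–C bridge from an alkyne. Set out from aldehyde 5 and homologate with dimethyl (1-diazo-2-oxopropyl)phosphonate (K2CO3, MeOH) to methyl 3-(4-ethynylphenoxy)-4-methoxybenzoate F2. Couple with 3-iodophenol (Pd(PPh3)2Cl2, CuI, Et3N) to methyl 3-{4-[(3-hydroxyphenyl)ethynyl]phenoxy}-4-methoxybenzoate F3, and hydrogenate (H2, Pd/C) to reach 8.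

**Step 5.** Fluoride displacement may be slow because the ring is activated only by the para-formyl group and carries an ortho-methoxy donor; prolonged heating then invites ester saponification by adventitious hydroxide. Fallback: reverse the polarity of the C–O bond formation. Set out from phenol 8 and carry out a Chan–Lam coupling with (4-formyl-2-methoxyphenyl)boronic acid (Cu(OAc)2, pyridine, 4 Å MS, CH2Cl2, air, rt), which gives 10 directly; it makes no new compound (F0).

## Further compounds

F0 | step 10 | none | none
F1 | step 8 | 3-[4-(2-{3-(4-formyl-2-methoxyphenoxy)phenyl}ethyl)phenoxy]-4-methoxybenzaldehyde | COc1ccc(C=O)cc1Oc1ccc(CCc2cccc(Oc3ccc(C=O)cc3OC)c2)cc1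
F2 | step 3 | methyl 3-(4-ethynylphenoxy)-4-methoxybenzoate | COC(=O)c1ccc(OC)c(Oc2ccc(C#C)cc2)c1
F3 | step 3 | methyl 3-{4-[(3-hydroxyphenyl)ethynyl]phenoxy}-4-methoxybenzoate | COC(=O)c1ccc(OC)c(Oc2ccc(C#Cc3cccc(O)c3)cc2)c1
F0 | step 5 | none | none
A1 | alternative 1 | [3-(4-{2-[3-(4-formyl-2-methoxyphenoxy)phenyl]ethyl}phenoxy)-4-methoxybenzyl]triphenylphosphonium bromide | [Br-].COc1ccc(C[P+](c2ccccc2)(c2ccccc2)c2ccccc2)cc1Oc1ccc(CCc2cccc(Oc3ccc(C=O)cc3OC)c2)cc1
A2 | alternative 2 | 3-[2-(4-{5-[2-(4-fluoro-3-nitrophenyl)ethyl]-2-methoxyphenoxy}phenyl)ethyl]phenol | Oc1cccc(CCc2ccc(Oc3cc(CCc4ccc(F)c([N+](=O)[O-])c4)ccc3OC)cc2)c1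
A3 | alternative 2 | nitro macrocycle: 20 with the ring A methoxy group replaced by NO2 | [O-][N+](=O)c1cc2ccc1Oc1cccc(c1)CCc1ccc(cc1)Oc1cc(ccc1OC)CC2
A4 | alternative 3 | 4-(bromomethyl)-1-[3-(bromomethyl)phenoxy]-2-methoxybenzene | COc1cc(CBr)ccc1Oc1cccc(CBr)c1
A5 | alternative 3 | {4-methoxy-3-[4-(sulfanylmethyl)phenoxy]phenyl}methanethiol | COc1ccc(CS)cc1Oc1ccc(CS)cc1
A6 | alternative 3 | 22-membered dithia-macrocycle with CH2–S–CH2 between rings A/D and between rings B/C | COc1cc2ccc1Oc1cccc(c1)CSCc1ccc(cc1)Oc1cc(ccc1OC)CSC2
A7 | alternative 3 | constitutional isomer of A6 with CH2–S–CH2 between rings A/C and between rings B/D | COc1cc2ccc1Oc1cccc(c1)CSCc1ccc(OC)c(c1)Oc1ccc(cc1)CSC2
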